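Ring letters: A is the dihydroxylated ring, B the para-linked ring, C the monohydroxylated ring, D the unsubstituted ring. The route rests on cutting the ring A carbon–oxygen(ring B) bond. Ring A carries this aryloxy carbon directly beside a hydroxyl-bearing carbon, the mark of ortho phenol coupling, so Tl(NO3)3 oxidation of a ring A 2,6-dibromophenol lets the ring B 2,6-dichlorophenol oxygen add to a C–Br carbon and closes the 17-membered ring in one operation, zinc then restoring the phenol. The precursor is an open chain: ring A dibromophenol and ring B dichlorophenol, both free, joined through ethylene bridges to the preformed ring D–O–ring C ether, ring C masked as methyl ether.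

Key step: step 11

Assumption: 2-hydroxy-3-methoxybenzyl alcohol (the borohydride reduction product of o-vanillin) is taken as the commercial ring C building block; the Wittig olefinations are expected to give E/Z mixtures (E drawn), carried on together because step 9 saturates both double bonds.

Step 1
Reactants: 1 3,5-dichloro-4-hydroxybenzaldehyde
Product: 2 4-(benzyloxy)-3,5-dichlorobenzaldehyde
Conditions: BnBr, K2CO3, DMF, 60 °C
Reagents that add atoms: benzyl bromide, BrCc1ccccc1
Why: Williamson etherification of the acidic dihalophenol with a primary benzylic bromide should proceed cleanly under carbonate base.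

Step 2
Reactants: 3 2-hydroxy-3-methoxybenzyl alcohol
Product: 4 (2-hydroxy-3-methoxybenzyl)triphenylphosphonium bromide
Conditions: PPh3·HBr, MeCN, reflux
Reagents that add atoms: triphenylphosphine hydrobromide, Br.c1ccc(cc1)P(c1ccccc1)c1ccccc1
Why: Phosphonium salt formation, in which the acid activates the electron-rich salicyl alcohol at the benzylic carbon and triphenylphosphine captures it, is a standard one-step entry to Wittig salts.

Step 3
Reactants: 4 (2-hydroxy-3-methoxybenzyl)triphenylphosphonium bromide; 2 4-(benzyloxy)-3,5-dichlorobenzaldehyde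
Product: 6 2-[2-(4-benzyloxy-3,5-dichlorophenyl)ethenyl]-6-methoxyphenol (E/Z mixture), via phenolate ylide 5 (not isolated)
Conditions: KOtBu (2.2 equiv), THF, 0 °C; then 2, 0 °C to rt
Reagents that add atoms: none
Why: Wittig olefination, in which two equivalents of base give the phenolate ylide 5 that adds to the electron-poor aldehyde 2; no stereocenter forms and the alkene geometry is irrelevant because step 9 saturates it.

Step 4
Reactants: 6 2-[2-(4-benzyloxy-3,5-dichlorophenyl)ethenyl]-6-methoxyphenol; 7 2-fluorobenzaldehyde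
Product: 8 2-{2-[2-(4-benzyloxy-3,5-dichlorophenyl)ethenyl]-6-methoxyphenoxy}benzaldehyde
Conditions: K2CO3, DMAc, 120 °C
Reagents that add atoms: none
Why: Nucleophilic aromatic substitution (SNAr), in which the phenoxide of 6 adds at the fluorine-bearing carbon of 7 with the ortho formyl group stabilising the Meisenheimer intermediate, sets the ring C–O–ring D ether while benzyl ether, aryl chlorides and stilbene stay inert to carbonate.

Step 5
Reactants: 9 3,5-dibromo-4-hydroxybenzaldehyde
Product: 10 4-(benzyloxy)-3,5-dibromobenzaldehyde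
Conditions: BnBr, K2CO3, DMF, 60 °C
Reagents that add atoms: benzyl bromide, BrCc1ccccc1
Why: Williamson etherification of the acidic dibromophenol, as in step 1.

Step 6
Reactants: 10 4-(benzyloxy)-3,5-dibromobenzaldehyde
Product: 11 [4-(benzyloxy)-3,5-dibromophenyl]methanol
Conditions: NaBH4, MeOH/THF, 0 °C
Reagents that add atoms: none
Why: Borohydride reduction of an aromatic aldehyde is chemoselective and leaves aryl bromides and the benzyl ether untouched.

Step 7
Reactants: 11 [4-(benzyloxy)-3,5-dibromophenyl]methanol
Product: 12 [4-(benzyloxy)-3,5-dibromobenzyl]triphenylphosphonium bromide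
Conditions: PPh3·HBr, MeCN, reflux
Reagents that add atoms: triphenylphosphine hydrobromide, Br.c1ccc(cc1)P(c1ccccc1)c1ccccc1
Why: Phosphonium salt formation through the benzylic bromide generated by HBr and quaternised by PPh3; the benzyl ether on the weakly basic dihalophenol oxygen should tolerate the mildly acidic salt.

Step 8
Reactants: 12 [4-(benzyloxy)-3,5-dibromobenzyl]triphenylphosphonium bromide; 8 2-{2-[2-(4-benzyloxy-3,5-dichlorophenyl)ethenyl]-6-methoxyphenoxy}benzaldehyde
Product: 14 1-benzyloxy-2,6-dibromo-4-[2-(2-{2-[2-(4-benzyloxy-3,5-dichlorophenyl)ethenyl]-6-methoxyphenoxy}phenyl)ethenyl]benzene (isomer mixture), via benzyl ylide 13 (not isolated)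
Conditions: KOtBu (1.1 equiv), THF, 0 °C; then 8, 0 °C to rt
Reagents that add atoms: none
Why: Wittig olefination of the non-enolisable aldehyde 8 with the semi-stabilised ylide 13 joins ring D to ring A; the geometry is again of no consequence.

Step 9
Reactants: 14 the bis-stilbene
Product: 15 1-benzyloxy-2,6-dibromo-4-[2-(2-{2-[2-(4-benzyloxy-3,5-dichlorophenyl)ethyl]-6-methoxyphenoxy}phenyl)ethyl]benzene
Conditions: TsNHNH2 (excess), NaOAc, THF/H2O, reflux
Reagents that add atoms: none
Why: Diimide reduction, in which HN=NH released from the sulfonyl hydrazide delivers H2 to each C=C through a concerted cyclic transition state, spares the C–Br, C–Cl and benzyl ether bonds that hydrogenation over palladium would cleave.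

Step 10
Reactants: 15 the saturated bis(benzyl ether)
Product: 16 2,6-dibromo-4-[2-(2-{2-[2-(3,5-dichloro-4-hydroxyphenyl)ethyl]-6-methoxyphenoxy}phenyl)ethyl]phenol
Conditions: BCl3, pentamethylbenzene, CH2Cl2, −78 to −20 °C
Reagents that add atoms: none
Why: Lewis-acid debenzylation, in which BCl3 activates the benzyl ether oxygens and pentamethylbenzene traps the benzyl cations (Friedel–Crafts), should free both halophenols at low temperature without touching the ring C methyl ether, the diaryl ether or the halogens.

Step 11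
Reactants: 16 the seco bis(halophenol)
Product: 18 macrocyclic ortho-hydroxy diaryl ether (ring A OH plus one Br; ring B two Cl; ring C OMe), via bromodienone 17 (not isolated)
Conditions: Tl(NO3)3·3H2O (3 equiv), MeOH/THF, 1 mM, −20 to 0 °C; then Zn dust, AcOH, rt
Reagents that add atoms: none
Why: Trivalent thallium removes two electrons from the ring A 2,6-dibromophenol, the more easily oxidised of the two halophenols, and the resulting phenoxonium-type species is captured at a C–Br ortho carbon by the ring B phenol oxygen to give the 6-aryloxy-2,6-dibromocyclohexa-2,4-dienone 17; zinc then removes the geminal bromine and rearomatises ring A. The closest known reaction type is the Tl(NO3)3 oxidative coupling of ortho,ortho'-dihalophenols to ortho-hydroxy diaryl ethers, which is established for macrocyclic substrates. The 17-membered ring closes by intramolecular C–O bond formation (ring B oxygen onto the ortho carbon of ring A) under high dilution. No stereocenter remains, since the quaternary carbon of 17 is racemic and is erased by the reduction. The step needs oxidation of ring A in preference to ring B, which the lower oxidation potential of the dibromophenol should secure; the site of attack is not an issue because the two C–Br carbons are symmetry-equivalent, and the four halogens and the para alkyl groups block C–C coupling.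

Step 12
Reactants: 18 the macrocyclic bromophenol
Product: 19 ring A O-methyl ether of 18
Conditions: MeI, K2CO3, DMF, rt
Reagents that add atoms: iodomethane, CI
Why: Williamson O-methylation masks the ring A phenol for the palladium step and is removed in step 15 together with the ring C methyl ether.

Step 13
Reactants: 19 the ring A methyl ether
Product: 21 macrocycle with ring A 4-methoxy-5-hydroxy pattern (ring B two Cl; ring C OMe), via pinacol boronate 20 (not isolated)
Conditions: B2pin2, PdCl2(dppf), KOAc, 1,4-dioxane, 90 °C; then 30% aq. H2O2, NaOH, THF, 0 °C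
Reagents that add atoms: hydrogen peroxide, OO (phenolic oxygen of 21); bis(pinacolato)diboron, CC1(C)OB(OC1(C)C)B1OC(C)(C)C(C)(C)O1 (boron of intermediate 20 only)
Why: Miyaura borylation followed by boronate oxidation: zerovalent palladium with dppf inserts into the C–Br bond but not into the hindered C–Cl bonds, and alkaline peroxide turns C–B into C–O by 1,2-aryl migration.

Step 14
Reactants: 21 the dichloro macrocyclic phenol
Product: 22 dechlorinated macrocycle (ring A 4-methoxy-5-hydroxy; ring C OMe)
Conditions: H2 (1 atm), 10% Pd/C, Et3N, MeOH/EtOAc, rt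
Reagents that add atoms: none
Why: Catalytic hydrodechlorination over palladium on carbon cleaves both aryl C–Cl bonds with the amine taking up HCl, while diaryl ethers, methyl ethers and the phenol are stable.

Step 15
Reactants: 22 the dechlorinated dimethyl ether
Product: 23 target macrocycle CNP0290892.0
Conditions: BBr3, CH2Cl2, −78 °C to rt
Reagents that add atoms: none
Why: BBr3 demethylation (Lewis-acid complexation, then SN2 attack of bromide on methyl) should release the ring A catechol and the ring C phenol, the diaryl ethers being resistant.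

Compound list
1 | 3,5-dichloro-4-hydroxybenzaldehyde | O=Cc1cc(Cl)c(O)c(Cl)c1 | starting material
2 | 4-(benzyloxy)-3,5-dichlorobenzaldehyde | O=Cc1cc(Cl)c(OCc2ccccc2)c(Cl)c1 | intermediate
3 | 2-hydroxy-3-methoxybenzyl alcohol | COc1cccc(CO)c1O | starting material
4 | (2-hydroxy-3-methoxybenzyl)triphenylphosphonium bromide | [Br-].COc1cccc(C[P+](c2ccccc2)(c2ccccc2)c2ccccc2)c1O | intermediate
5 | potassium 2-methoxy-6-[(triphenylphosphoranylidene)methyl]phenolate (phenolate ylide, not isolated) | [K+].COc1cccc(C=P(c2ccccc2)(c2ccccc2)c2ccccc2)c1[O-] | intermediate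
6 | 2-[2-(4-benzyloxy-3,5-dichlorophenyl)ethenyl]-6-methoxyphenol (E/Z mixture, E drawn) | COc1cccc(/C=C/c2cc(Cl)c(OCc3ccccc3)c(Cl)c2)c1O | intermediate
7 | 2-fluorobenzaldehyde | O=Cc1ccccc1F | starting material
8 | 2-{2-[2-(4-benzyloxy-3,5-dichlorophenyl)ethenyl]-6-methoxyphenoxy}benzaldehyde (E/Z mixture, E drawn) | COc1cccc(/C=C/c2cc(Cl)c(OCc3ccccc3)c(Cl)c2)c1Oc1ccccc1C=O | intermediate
9 | 3,5-dibromo-4-hydroxybenzaldehyde | O=Cc1cc(Br)c(O)c(Br)c1 | starting material
10 | 4-(benzyloxy)-3,5-dibromobenzaldehyde | O=Cc1cc(Br)c(OCc2ccccc2)c(Br)c1 | intermediate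
11 | [4-(benzyloxy)-3,5-dibromophenyl]methanol | OCc1cc(Br)c(OCc2ccccc2)c(Br)c1 | intermediate
12 | [4-(benzyloxy)-3,5-dibromobenzyl]triphenylphosphonium bromide | [Br-].Brc1cc(C[P+](c2ccccc2)(c2ccccc2)c2ccccc2)cc(Br)c1OCc1ccccc1 | intermediate
13 | [4-(benzyloxy)-3,5-dibromobenzylidene]triphenylphosphorane (benzyl ylide, not isolated) | Brc1cc(C=P(c2ccccc2)(c2ccccc2)c2ccccc2)cc(Br)c1OCc1ccccc1 | intermediate
14 | bis-stilbene: ring A 4-benzyloxy-3,5-dibromophenyl and ring B 4-benzyloxy-3,5-dichlorophenyl, each joined by CH=CH to the ring D–O–ring C(OMe) core (isomer mixture, E,E drawn) | COc1cccc(/C=C/c2cc(Cl)c(OCc3ccccc3)c(Cl)c2)c1Oc1ccccc1/C=C/c1cc(Br)c(OCc2ccccc2)c(Br)c1 | intermediate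
15 | saturated bis(benzyl ether): as 14 with both bridges CH2CH2 | COc1cccc(CCc2cc(Cl)c(OCc3ccccc3)c(Cl)c2)c1Oc1ccccc1CCc1cc(Br)c(OCc2ccccc2)c(Br)c1 | intermediate
16 | 2,6-dibromo-4-[2-(2-{2-[2-(3,5-dichloro-4-hydroxyphenyl)ethyl]-6-methoxyphenoxy}phenyl)ethyl]phenol (seco bis(halophenol), key-step precursor) | Oc1c(Br)cc(CCc2ccccc2Oc2c(OC)cccc2CCc2cc(Cl)c(O)c(Cl)c2)cc1Br | intermediate
17 | macrocyclic 6-aryloxy-2,6-dibromocyclohexa-2,4-dienone (ring A oxidised, racemic at the O/Br carbon, not isolated) | O=C1C(Br)=CC2=CC1(Br)Oc1c(Cl)cc(cc1Cl)CCc1cccc(OC)c1Oc1ccccc1CC2 | intermediate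
18 | 17-membered macrocycle: ring A 4-hydroxy-5-bromo-3-aryloxy, ring B 3,5-dichloro, ring C methoxy | Oc1c(Br)cc2cc1Oc1c(Cl)cc(cc1Cl)CCc1cccc(OC)c1Oc1ccccc1CC2 | intermediate
19 | ring A O-methyl ether of 18 | COc1c(Br)cc2cc1Oc1c(Cl)cc(cc1Cl)CCc1cccc(OC)c1Oc1ccccc1CC2 | intermediate
20 | ring A pinacol boronate (Bpin in place of Br of 19, not isolated) | COc1c(B3OC(C)(C)C(C)(C)O3)cc2cc1Oc1c(Cl)cc(cc1Cl)CCc1cccc(OC)c1Oc1ccccc1CC2 | intermediate
21 | macrocycle with ring A 4-methoxy-5-hydroxy, ring B 3,5-dichloro, ring C methoxy | COc1c(O)cc2cc1Oc1c(Cl)cc(cc1Cl)CCc1cccc(OC)c1Oc1ccccc1CC2 | intermediate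
22 | dechlorinated macrocycle with ring A 4-methoxy-5-hydroxy and ring C methoxy | COc1c(O)cc2cc1Oc1ccc(cc1)CCc1cccc(OC)c1Oc1ccccc1CC2 | intermediate
23 | CNP0290892.0 (achiral macrocyclic bis(bibenzyl), ring A catechol, ring C phenol) | Oc1cc2cc(c1O)Oc1ccc(cc1)CCc1cccc(O)c1Oc1ccccc1CC2 | target

Total step count: 15. Longest linear sequence: 11 steps (for example steps 5 to 15 from 9).

Steps most likely to fail

Step 11. The oxidation may begin at ring B instead of ring A, because the two halophenols differ only modestly in oxidation potential; that would reverse the ether connectivity. Intermolecular coupling may also outrun ring closure and give oligomers. The fallback closes the same ring A C–O bond by Ullmann etherification; it sets out from 4 and comes back at 23. Ylide 5 from 4 is condensed with commercial 4-bromobenzaldehyde to 2-[2-(4-bromophenyl)ethenyl]-6-methoxyphenol F1, and SNAr with 7 (K2CO3, DMAc, 120 °C) should give 2-{2-[2-(4-bromophenyl)ethenyl]-6-methoxyphenoxy}benzaldehyde F2. Commercial 3-hydroxy-4,5-dimethoxybenzaldehyde is reduced with NaBH4 to 3-hydroxy-4,5-dimethoxybenzyl alcohol F3 and converted with PPh3·HBr into (3-hydroxy-4,5-dimethoxybenzyl)triphenylphosphonium bromide F4. Its phenolate ylide F5 (KOtBu, 2.2 equiv, THF) and F2 should give the bromo bis-stilbene phenol F6, which diimide (TsNHNH2, NaOAc) reduces to the saturated bromo phenol F7. Intramolecular Ullmann coupling (CuI, N,N-dimethylglycine, Cs2CO3, 1,4-dioxane, 100 °C, high dilution) of the ring A phenol with the ring B aryl bromide should give the tri-O-methyl macrocycle F8, and BBr3 then gives 23.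

Step 4. Attack by the doubly ortho-substituted phenoxide may be slow enough for base-induced loss of the aldehyde (disproportionation, condensation) or benzyl transfer from the dichlorophenyl ether to compete. The fallback sets out from 6 and comes back at 8: SNAr with the more robust 2-fluorobenzonitrile (Cs2CO3, DMSO, 110 °C) should give 2-{2-[2-(4-benzyloxy-3,5-dichlorophenyl)ethenyl]-6-methoxyphenoxy}benzonitrile F9, and partial reduction with DIBAL-H (toluene, −78 °C, acidic work-up) unmasks aldehyde 8.

Step 3. The phenolate–phosphonium zwitterion may expel PPh3 towards an ortho-quinone methide and oligomerise before the second deprotonation. The fallback reverses the polarity of the olefination; it sets out from 2 and comes back at 6. NaBH4 reduces 2 to [4-(benzyloxy)-3,5-dichlorophenyl]methanol F10, and PPh3·HBr converts this into [4-(benzyloxy)-3,5-dichlorobenzyl]triphenylphosphonium bromide F11. KOtBu gives [4-(benzyloxy)-3,5-dichlorobenzylidene]triphenylphosphorane F12, which is combined with the potassium phenolate of commercial o-vanillin (2-hydroxy-3-methoxybenzaldehyde) to give 6.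

Further compounds
F1 | step 11 | 2-[2-(4-bromophenyl)ethenyl]-6-methoxyphenol (E/Z, E drawn) | COc1cccc(/C=C/c2ccc(Br)cc2)c1O
F2 | step 11 | 2-{2-[2-(4-bromophenyl)ethenyl]-6-methoxyphenoxy}benzaldehyde (E/Z, E drawn) | COc1cccc(/C=C/c2ccc(Br)cc2)c1Oc1ccccc1C=O
F3 | step 11 | 3-hydroxy-4,5-dimethoxybenzyl alcohol | COc1cc(CO)cc(O)c1OC
F4 | step 11 | (3-hydroxy-4,5-dimethoxybenzyl)triphenylphosphonium bromide | [Br-].COc1cc(C[P+](c2ccccc2)(c2ccccc2)c2ccccc2)cc(O)c1OC
F5 | step 11 | potassium 2,3-dimethoxy-5-[(triphenylphosphoranylidene)methyl]phenolate | [K+].COc1cc(C=P(c2ccccc2)(c2ccccc2)c2ccccc2)cc([O-])c1OC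
F6 | step 11 | bromo bis-stilbene phenol (ring A 3-hydroxy-4,5-dimethoxyphenyl, ring B 4-bromophenyl; isomer mixture, E,E drawn) | COc1cccc(/C=C/c2ccc(Br)cc2)c1Oc1ccccc1/C=C/c1cc(O)c(OC)c(OC)c1
F7 | step 11 | saturated bromo phenol (as F6 with CH2CH2 bridges) | COc1cccc(CCc2ccc(Br)cc2)c1Oc1ccccc1CCc1cc(O)c(OC)c(OC)c1
F8 | step 11 | tri-O-methyl ether of 23 (ring A 4,5-dimethoxy, ring C methoxy) | COc1cc2cc(c1OC)Oc1ccc(cc1)CCc1cccc(OC)c1Oc1ccccc1CC2
F9 | step 4 | 2-{2-[2-(4-benzyloxy-3,5-dichlorophenyl)ethenyl]-6-methoxyphenoxy}benzonitrile (E/Z, E drawn) | COc1cccc(/C=C/c2cc(Cl)c(OCc3ccccc3)c(Cl)c2)c1Oc1ccccc1C#N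
F10 | step 3 | [4-(benzyloxy)-3,5-dichlorophenyl]methanol | OCc1cc(Cl)c(OCc2ccccc2)c(Cl)c1
F11 | step 3 | [4-(benzyloxy)-3,5-dichlorobenzyl]triphenylphosphonium bromide | [Br-].Clc1cc(C[P+](c2ccccc2)(c2ccccc2)c2ccccc2)cc(Cl)c1OCc1ccccc1
F12 | step 3 | [4-(benzyloxy)-3,5-dichlorobenzylidene]triphenylphosphorane | Clc1cc(C=P(c2ccccc2)(c2ccccc2)c2ccccc2)cc(Cl)c1OCc1ccccc1
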